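## The problem

Integracin D is an ester of two 5-alkylresorcinol units. Ring A is a 2,4-dihydroxy-6-alkylbenzoate: C1 carries the ester carbonyl, C2 and C4 carry hydroxyls, and C6 carries an (S)-8-acetoxyundecyl chain. The ester oxygen is O4 of an (S)-undecan-4-ol whose C11 bears ring B, a resorcinol with one free hydroxyl (C3') and one hydrogen sulfate (C5').

The ester joins a benzoic acid with two ortho substituents to a secondary alcohol, which is the worst place in the molecule to form an ester late. The two stereocenters are both (S)-configured propyl carbinols. They lie seven methylenes from the rings and far from each other, so neither can control the other and each must be brought in enantiopure. Because both are PrCH(O)CH2 units, one chiral building block can serve for both.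

Ring B needs its two equivalent phenols told apart. The aryl hydrogen sulfate does not tolerate acid, and the acetate and the benzoate ester do not tolerate base, hydride or strong nucleophiles. The sulfate therefore has to travel masked and the last steps have to be close to neutral.

The enabling feature is in ring A. C1 and C6 are adjacent and are the two ends of a 2-alkynoate, and C2–C5 with oxygen on C2 and C4 correspond to a butadiene oxygenated twice at one terminus and once at C3. Ring A can therefore be grown onto an ester that already exists.

## Retrosynthesis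

**Unmasking (32 ⇒ 30 ⇒ 29).** The S–O bond to a 2,2,2-trichloroethyl group is cut last, so that the free sulfate appears only in a neutral reductive step that leaves both esters alone. Before that, the O–CH3 bond at C2 of ring A and the O–benzyl bond on ring B are cut together by a boron Lewis acid, giving 30 from 29. Carrying a free sulfate or free phenols further back would make every earlier intermediate polar and incompatible with the ring-forming step. The forward reactions must spare the acetate, the hindered ester and the sulfate diester.

**Ring A (29 ⇒ 20 + 26).** Ring bonds C1–C2 and C5–C6 are cut, which returns the ynoate 20 and the diene 26. The neighbouring cut, at the ester C–O bond of 29, would require acylation of a secondary alcohol by a 2,6-disubstituted benzoic acid. The ring cut avoids this because the ester predates the arene. The precursor 20 is acyclic and 26 has four carbons. The forward reaction must fix the orientation (chain ortho to the ester, oxygens at C2 and C4) and tolerate the acetate, benzyl ether and sulfate diester on heating.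

**Ester (20 ⇒ 11 + 19).** The acyl–oxygen bond is cut to give the ring B alcohol 11 and the linear alkynoic acid 19. At this stage the acid is unhindered, so a carbodiimide coupling should suffice. The carbinol C–O bond is not touched, so its configuration is retained. Each half carries one stereocenter and about half the carbons.

**Ring B alcohol (11 ⇒ 10 ⇒ 6 + 8; 8 ⇒ 7).** The S–O bond of the sulfate diester is cut to give phenol 10. The aryl–CH2 bond of 10 is then cut to give alkenol 6 and aryl bromide 8, to be joined by hydroboration and palladium-catalysed alkyl–aryl coupling. Olefination or alkynylation routes to the same bond would need a hydrogenation that the benzyl ether does not survive. Sulfation is placed after the coupling because the trichloroethyl ester is sensitive to the aqueous base of the coupling. Bromide 8 comes from 7 by etherification of one of two equivalent hydroxyls. The forward sequence must sulfate the phenol of 10 in preference to its secondary hydroxyl.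

**Alkynoic acid (19 ⇒ 17 ⇒ 15 ⇒ 14 ⇒ 3 + 12).** The acetate is removed first, giving 17, because it would not survive the base used to metallate the alkyne. The C1–C2 bond of 17 is cut by carboxylation to give the terminal alkynol 15. Alkynol 15 is traced to its internal isomer 14 by base-mediated migration of the triple bond, and the C5–C6 bond of 14 is cut to give epoxide 3 and oct-1-yne 12. This reaches 15 in two operations from 3. A route through a terminal alkene would need hydroboration, oxidation and homologation.

**Shared chiral source (6 ⇒ 3 + 4 via 5; 3 ⇒ 2 ⇒ 1).** The C5–C6 bond of 6 is cut to give epoxide 3 and the Grignard reagent 5 made from 6-bromohex-1-ene 4. Epoxide 3 comes from chlorohydrin 2 and this from (S)-epichlorohydrin 1. Both stereocenters of the target thus come from a single chiral-pool epoxide by reactions that never break a bond at the stereocenter. A separate asymmetric step for each center would be longer and would add an enantioselectivity question.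

**Diene (26 ⇒ 25 ⇒ 24 ⇒ 21 + 22 via 23).** The O–Si bond of 26 is cut to give ketone 25. The two C–OMe bonds are traced to the dichlorovinyl ketone 24, and its C2–C3 bond is cut to give 1,1-dichloroethene 21 and acetyl chloride 22, with 23 as the primary adduct. These are three steps from bulk chemicals, each of a classical type.

## Roads not taken

**Alternative 1:** Ring A is taken from a preformed arene, and the cut is made at the C6–CH2 bond and the C1–carboxyl bond. In the forward sense 1-fluoro-3,5-diisopropoxybenzene A1 would be lithiated next to fluorine and lose fluoride to give 3,5-diisopropoxybenzyne A2. The chain Grignard reagent A3 would add at the aryne carbon remote from the flanking alkoxy group, and the arylmagnesium formed at C1 would be carboxylated to give acid A4.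

- Merits: both adjacent substituents are set in one flask at low temperature, the orientation is fixed by the alkoxy group, and no sensitive group is heated. On ring A alone this is at least as safe as the cycloaddition, and shorter than the three-step preparation of 26.
- Weak points: A4 is a 2,6-disubstituted benzoic acid that must still be esterified with the secondary alcohol 11. The Grignard reagent cannot carry the acetate, so a silyl ether has to be exchanged later. Two isopropyl ethers must be cleaved, one of them without help from chelation.
- Comparison: the chosen plan accepts a thermal step on an elaborate substrate and a methyl ether at C2. In return the ester is made from an unhindered alkynoic acid before ring A exists, which removes the hardest bond construction of this alternative.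

**Alternative 2:** The cut is made in the chain of the ring B alcohol, at both C–C bonds of C6 of the undecanol. Lithiated 2-(tert-butyldimethylsilyl)-1,3-dithiane A5 would open epoxide 3 at its CH2 group. A polar additive would trigger the 1,4-Brook shift of silicon to the new alkoxide, and the regenerated dithiane anion would be alkylated by 1,3-bis(benzyloxy)-5-(5-iodopentyl)benzene A6 to give A7.

- Merits: three components are joined in one operation from the same chiral source 3. The carbinol emerges already silylated, which the chosen plan does not have: it must sulfate the phenol of 10 beside a free secondary hydroxyl.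
- Weak points: the dithiane carbon has no function in the target and must be removed by reductive desulfurisation in the presence of two benzyl ethers. A6 needs several steps. The two ring B oxygens carry the same group, so their differentiation is only postponed. Ring A and the hindered ester are not addressed.
- Comparison: the chosen plan reaches 10 from 6 and 8 in one operation, and its key step deals with ring A.

**Alternative 3:** The cut is made inside ring B, at C3'–C4' and C5'–C6'. Heating the 3-alkylcyclobutenone A8 with (triisopropylsilyloxy)ethyne A9 would open A8 to a vinylketene. This would add the ynol ether in a [2+2] sense, open again and close by 6π electrocyclisation to give the phenol A10 (Danheiser benzannulation).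

- Merits: the two oxygens of ring B are formed already differentiated, one free and one silylated. This is better than the statistical etherification of 7 in the chosen plan.
- Weak points: the ring it builds is the one that can be bought as 7. A8 must be made with the chain and stereocenter attached, and A9 is a sensitive reagent. Ring A and the hindered ester remain unsolved.
- Comparison: the chosen plan accepts one statistical step on a cheap arene, and spends its ring-forming step on ring A, where it also solves the ester problem.

Key step: step 15

Assumption 1: 2,2,2-trichloroethyl chlorosulfate is treated as a purchasable reagent (it is otherwise one step from 2,2,2-trichloroethanol and sulfuryl chloride).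
Assumption 2: the target is drawn as the free aryl hydrogen sulfate; the zinc step should deliver its ammonium salt 31, and brief cold acidification is taken to give the acid form 32.

## Steps

Step 1
Reactants: 1 (S)-epichlorohydrin
Product: 2 (S)-1-chloropentan-2-ol
Conditions: EtMgBr, CuI (10 mol%), THF, −40 to −20 °C; aq. NH4Cl
Reagents that add atoms: ethylmagnesium bromide, CC[Mg]Br
Why: Copper-catalysed Grignard opening of a terminal epoxide should occur at the unsubstituted ring carbon and faster than displacement of chloride; the C–O bond at the stereocenter is not broken, so the (S) configuration is carried over.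

Step 2
Reactants: 2 (S)-1-chloropentan-2-ol
Product: 3 (S)-2-propyloxirane
Conditions: powdered NaOH, Et2O, rt; distillation
Reagents that add atoms: none
Why: Intramolecular Williamson displacement of the primary chloride by the alkoxide closes the epoxide; the stereocenter is untouched and keeps the (S) descriptor.

Step 3
Reactants: 4 6-bromohex-1-ene; 3 (S)-2-propyloxirane
Product: 6 (S)-undec-10-en-4-ol, via hex-5-enylmagnesium bromide 5 (not isolated)
Conditions: Mg, THF, rt; then CuI (10 mol%), 3, −30 to 0 °C; aq. NH4Cl
Reagents that add atoms: none
Why: Copper-catalysed Grignard opening of the monosubstituted epoxide at its CH2 group gives the secondary alcohol; the carbinol C–O bond is not involved, so the center stays (S).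

Step 4
Reactants: 7 5-bromoresorcinol
Product: 8 3-(benzyloxy)-5-bromophenol
Conditions: BnBr (1.0 equiv), K2CO3, acetone, reflux
Reagents that add atoms: benzyl bromide, BrCc1ccccc1
Why: Williamson etherification of one of two equivalent phenols; the outcome is statistical, the mono-ether should be separable from the diether and from recovered 7, and both of these can be recycled.

Step 5
Reactants: 6 (S)-undec-10-en-4-ol; 8 3-(benzyloxy)-5-bromophenol
Product: 10 (S)-3-(benzyloxy)-5-(8-hydroxyundecyl)phenol, via alkylborane 9 (not isolated)
Conditions: 9-BBN (2.2 equiv), THF, 0 °C to rt; then 8, Pd(dppf)Cl2 (5 mol%), aq. K3PO4, DMF, 60 °C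
Reagents that add atoms: none
Why: Anti-Markovnikov hydroboration of the terminal alkene followed by B-alkyl Suzuki–Miyaura coupling; the second equivalent of borane is taken up by the hydroxyl as a borinate that hydrolyses on work-up, and the phenoxide sits meta to bromine so it should not slow oxidative addition to zerovalent palladium.

Step 6
Reactants: 10 (S)-3-(benzyloxy)-5-(8-hydroxyundecyl)phenol
Product: 11 3-(benzyloxy)-5-[(S)-8-hydroxyundecyl]phenyl 2,2,2-trichloroethyl sulfate
Conditions: Cl3CCH2OSO2Cl (1.1 equiv), Et3N (1.2 equiv), DMAP (10 mol%), THF, 0 °C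
Reagents that add atoms: 2,2,2-trichloroethyl chlorosulfate, O=S(=O)(Cl)OCC(Cl)(Cl)Cl
Why: O-sulfonylation of a phenol by a chlorosulfate ester under amine base; the phenol is largely ionised by Et3N and should react far faster than the neutral secondary alcohol, as in selective sulfonylation of phenols beside aliphatic hydroxyls.

Step 7
Reactants: 12 oct-1-yne; 3 (S)-2-propyloxirane
Product: 14 (S)-tridec-6-yn-4-ol, via lithium oct-1-ynide 13 (not isolated)
Conditions: n-BuLi, THF, −78 °C; BF3·OEt2, then 3, −78 °C; aq. NH4Cl
Reagents that add atoms: none
Why: BF3-promoted opening of a terminal epoxide by a lithium acetylide occurs at the CH2 group under SN2 control; the stereocenter is not attacked and remains (S).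

Step 8
Reactants: 14 (S)-tridec-6-yn-4-ol
Product: 15 (S)-tridec-12-yn-4-ol
Conditions: KH (4 equiv), H2N(CH2)3NH2, 0 °C to rt; aq. NH4Cl
Reagents that add atoms: none
Why: Alkyne zipper isomerisation: the potassium amide moves the triple bond through allene intermediates to the chain end, where it is trapped as the acetylide; migration towards the carbinol is blocked by the alkoxide, so the stereocenter should not be touched.

Step 9
Reactants: 15 (S)-tridec-12-yn-4-ol
Product: 17 (S)-11-hydroxytetradec-2-ynoic acid, via dilithium alkoxide acetylide 16 (not isolated)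
Conditions: n-BuLi (2.2 equiv), THF, −78 to 0 °C; CO2, −78 °C to rt; aq. HCl
Reagents that add atoms: carbon dioxide, O=C=O
Why: Carboxylation of a lithium acetylide; the alkoxide is protected as its lithium salt, and any alkyl carbonate formed at oxygen loses CO2 on acidification.

Step 10
Reactants: 17 (S)-11-hydroxytetradec-2-ynoic acid
Product: 19 (S)-11-acetoxytetradec-2-ynoic acid, via mixed anhydride 18 (not isolated)
Conditions: Ac2O (3 equiv), pyridine, DMAP (5 mol%), CH2Cl2, 0 °C to rt; then H2O, rt; dil. HCl
Reagents that add atoms: acetic anhydride, CC(=O)OC(C)=O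
Why: Standard O-acetylation of a hydroxy acid; the carboxyl is converted in passing to the mixed anhydride, which is hydrolysed selectively by water before isolation, and the excess of anhydride keeps intermolecular esterification down.

Step 11
Reactants: 11 3-(benzyloxy)-5-[(S)-8-hydroxyundecyl]phenyl 2,2,2-trichloroethyl sulfate; 19 (S)-11-acetoxytetradec-2-ynoic acid
Product: 20 (S)-11-[3-(benzyloxy)-5-{[(2,2,2-trichloroethoxy)sulfonyl]oxy}phenyl]undecan-4-yl (S)-11-acetoxytetradec-2-ynoate
Conditions: DCC (1.2 equiv), DMAP (10 mol%), CH2Cl2, 0 °C to rt
Reagents that add atoms: none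
Why: Steglich esterification of an unhindered alkynoic acid with a secondary alcohol; the acyl–oxygen bond is formed, so the carbinol configuration is retained, and the low temperature limits base-induced isomerisation of the ynoate.

Step 12
Reactants: 21 1,1-dichloroethene; 22 acetyl chloride
Product: 24 4,4-dichlorobut-3-en-2-one, via 4,4,4-trichlorobutan-2-one 23 (not isolated)
Conditions: AlCl3 (1.1 equiv), CH2Cl2, 0 °C to rt; ice water; steam distillation
Reagents that add atoms: none
Why: Friedel–Crafts-type acylation of the alkene at its CH2 terminus gives the chloride-trapped adduct, and the β-trichloromethyl ketone loses HCl on heating to the conjugated dichlorovinyl ketone.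

Step 13
Reactants: 24 4,4-dichlorobut-3-en-2-one
Product: 25 4,4-dimethoxybut-3-en-2-one
Conditions: NaOMe (2.2 equiv), MeOH, 0 °C to rt
Reagents that add atoms: sodium methoxide, C[O-].[Na+]
Why: Two successive addition–elimination reactions at the β-carbon of the vinylogous acid chloride replace both chlorides by methoxide.

Step 14
Reactants: 25 4,4-dimethoxybut-3-en-2-one
Product: 26 1,1-dimethoxy-3-(trimethylsilyloxy)buta-1,3-diene
Conditions: LiN(iPr)2 (1.1 equiv), THF, −78 °C; Me3SiCl; distillation
Reagents that add atoms: chlorotrimethylsilane, C[Si](C)(C)Cl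
Why: Kinetic deprotonation of the methyl ketone gives the cross-conjugated enolate, and O-silylation gives the 2-siloxydiene; the compound is moisture-sensitive and is to be used freshly distilled.

Step 15
Reactants: 20 (S)-11-[3-(benzyloxy)-5-{[(2,2,2-trichloroethoxy)sulfonyl]oxy}phenyl]undecan-4-yl (S)-11-acetoxytetradec-2-ynoate; 26 1,1-dimethoxy-3-(trimethylsilyloxy)buta-1,3-diene
Product: 29 (S)-11-[3-(benzyloxy)-5-{[(2,2,2-trichloroethoxy)sulfonyl]oxy}phenyl]undecan-4-yl 2-[(S)-8-acetoxyundecyl]-4-hydroxy-6-methoxybenzoate, via cyclohexadiene cycloadduct 27 (not isolated), via aryl trimethylsilyl ether 28 (not isolated)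
Conditions: 26 (3 equiv), toluene, 120 °C, sealed tube; then 1 M HCl, THF, rt
Reagents that add atoms: none
Why: The electron-rich ketene acetal diene 26 and the electron-poor ynoate 20 should combine in a normal-demand, strongly asynchronous Diels–Alder reaction in which the unsubstituted CH2 terminus of 26 bonds first to the chain-bearing β-carbon (ring bond C5–C6) and the acetal carbon then closes onto the α-carbon (C1–C2), giving the cyclohexa-1,4-diene ketal 27. The closest known reaction type is the cycloaddition of alkyl 2-alkynoates with 1,1-dialkoxy-3-siloxybuta-1,3-dienes followed by aromatisation to 4-hydroxy-2-alkoxy-6-alkylbenzoates, which is also known for ynoates with long functionalised chains. Ring A is closed intermolecularly as a six-membered carbocycle in a [4+2] mode, with C2–C5 from the diene and C1 and C6 from the alkyne. Adduct 27 should aromatise under the reaction conditions by 1,4-elimination of methanol (methoxy from C2, hydrogen from C5) to the silyl ether 28, and the acidic work-up cleaves the O–Si bond to give phenol 29. No stereocenter is formed, and the two remote carbinol centers cannot epimerise under neutral heating. The only selectivity needed is regiochemical; it is secured by the match between the diene terminus made nucleophilic by all three oxygens and the β-carbon made electrophilic by the ester, and a stepwise conjugate addition followed by ring closure would lead to the same arene. Compound 20 has no O–H group that could protonate the diene, and the acetate, benzyl ether and trichloroethyl sulfate should be spectators. The hindered ester is already in place, so no acylation by a 2,6-disubstituted benzoic acid is ever needed.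

Step 16
Reactants: 29 (S)-11-[3-(benzyloxy)-5-{[(2,2,2-trichloroethoxy)sulfonyl]oxy}phenyl]undecan-4-yl 2-[(S)-8-acetoxyundecyl]-4-hydroxy-6-methoxybenzoate
Product: 30 (S)-11-[3-hydroxy-5-{[(2,2,2-trichloroethoxy)sulfonyl]oxy}phenyl]undecan-4-yl 2-[(S)-8-acetoxyundecyl]-4,6-dihydroxybenzoate
Conditions: BCl3 (6 equiv), C6HMe5 (3 equiv), CH2Cl2, −78 to 0 °C; aq. NaHCO3
Reagents that add atoms: none
Why: Lewis-acid ether cleavage: the aryl benzyl ether is cleaved at low temperature with pentamethylbenzene trapping the benzyl cation, and the methyl ether ortho to the ester carbonyl is cleaved through a six-membered boron chelate; alkyl esters and the electron-poor sulfate diester are poor donors towards BCl3 and should survive.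

Step 17
Reactants: 30 (S)-11-[3-hydroxy-5-{[(2,2,2-trichloroethoxy)sulfonyl]oxy}phenyl]undecan-4-yl 2-[(S)-8-acetoxyundecyl]-4,6-dihydroxybenzoate
Product: 32 Integracin D, via ammonium salt 31 (not isolated)
Conditions: Zn dust, HCO2NH4, MeOH, rt; then cold dil. HCl (pH 2), EtOAc extraction
Reagents that add atoms: none
Why: Reductive fragmentation of the 2,2,2-trichloroethyl ester by zinc (two-electron reduction of a C–Cl bond, then β-elimination of the sulfate monoester) proceeds near neutral pH, so the acetate and the benzoate are not touched; brief cold acidification converts the ammonium salt to the acid form.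

## Compound list

1 | (S)-epichlorohydrin [(S)-2-(chloromethyl)oxirane] | ClC[C@@H]1CO1 | starting material
2 | (S)-1-chloropentan-2-ol | CCC[C@H](O)CCl | intermediate
3 | (S)-2-propyloxirane | CCC[C@H]1CO1 | intermediate
4 | 6-bromohex-1-ene | C=CCCCCBr | starting material
5 | hex-5-enylmagnesium bromide | C=CCCCC[Mg]Br | intermediate
6 | (S)-undec-10-en-4-ol | CCC[C@H](O)CCCCCC=C | intermediate
7 | 5-bromoresorcinol | Oc1cc(O)cc(Br)c1 | starting material
8 | 3-(benzyloxy)-5-bromophenol | Oc1cc(Br)cc(OCc2ccccc2)c1 | intermediate
9 | 9-[(S)-8-(9-borabicyclo[3.3.1]nonan-9-yloxy)undecyl]-9-borabicyclo[3.3.1]nonane | CCC[C@H](OB1C2CCCC1CCC2)CCCCCCCB1C2CCCC1CCC2 | intermediate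
10 | (S)-3-(benzyloxy)-5-(8-hydroxyundecyl)phenol | CCC[C@H](O)CCCCCCCc1cc(O)cc(OCc2ccccc2)c1 | intermediate
11 | 3-(benzyloxy)-5-[(S)-8-hydroxyundecyl]phenyl 2,2,2-trichloroethyl sulfate | CCC[C@H](O)CCCCCCCc1cc(OCc2ccccc2)cc(OS(=O)(=O)OCC(Cl)(Cl)Cl)c1 | intermediate
12 | oct-1-yne | CCCCCCC#C | starting material
13 | lithium oct-1-ynide | [Li]C#CCCCCCC | intermediate
14 | (S)-tridec-6-yn-4-ol | CCC[C@H](O)CC#CCCCCCC | intermediate
15 | (S)-tridec-12-yn-4-ol | CCC[C@H](O)CCCCCCCC#C | intermediate
16 | dilithium salt of (S)-tridec-12-yn-4-ol (lithium alkoxide, lithium acetylide) | CCC[C@H](O[Li])CCCCCCCC#C[Li] | intermediate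
17 | (S)-11-hydroxytetradec-2-ynoic acid | CCC[C@H](O)CCCCCCCC#CC(=O)O | intermediate
18 | acetic (S)-11-acetoxytetradec-2-ynoic anhydride | CCC[C@H](OC(C)=O)CCCCCCCC#CC(=O)OC(C)=O | intermediate
19 | (S)-11-acetoxytetradec-2-ynoic acid | CCC[C@H](OC(C)=O)CCCCCCCC#CC(=O)O | intermediate
20 | (S)-11-[3-(benzyloxy)-5-{[(2,2,2-trichloroethoxy)sulfonyl]oxy}phenyl]undecan-4-yl (S)-11-acetoxytetradec-2-ynoate | CCC[C@@H](CCCCCCCC#CC(=O)O[C@@H](CCC)CCCCCCCc1cc(OCc2ccccc2)cc(OS(=O)(=O)OCC(Cl)(Cl)Cl)c1)OC(C)=O | intermediate
21 | 1,1-dichloroethene | C=C(Cl)Cl | starting material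
22 | acetyl chloride | CC(=O)Cl | starting material
23 | 4,4,4-trichlorobutan-2-one | CC(=O)CC(Cl)(Cl)Cl | intermediate
24 | 4,4-dichlorobut-3-en-2-one | CC(=O)C=C(Cl)Cl | intermediate
25 | 4,4-dimethoxybut-3-en-2-one | CC(=O)C=C(OC)OC | intermediate
26 | 1,1-dimethoxy-3-(trimethylsilyloxy)buta-1,3-diene | COC(OC)=CC(=C)O[Si](C)(C)C | intermediate
27 | (S)-11-[3-(benzyloxy)-5-{[(2,2,2-trichloroethoxy)sulfonyl]oxy}phenyl]undecan-4-yl 2-[(S)-8-acetoxyundecyl]-6,6-dimethoxy-4-(trimethylsilyloxy)cyclohexa-1,4-diene-1-carboxylate | CCC[C@@H](CCCCCCCC1=C(C(=O)O[C@@H](CCC)CCCCCCCc2cc(OCc3ccccc3)cc(OS(=O)(=O)OCC(Cl)(Cl)Cl)c2)C(OC)(OC)C=C(O[Si](C)(C)C)C1)OC(C)=O | intermediate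
28 | (S)-11-[3-(benzyloxy)-5-{[(2,2,2-trichloroethoxy)sulfonyl]oxy}phenyl]undecan-4-yl 2-[(S)-8-acetoxyundecyl]-6-methoxy-4-(trimethylsilyloxy)benzoate | CCC[C@@H](CCCCCCCc1cc(O[Si](C)(C)C)cc(OC)c1C(=O)O[C@@H](CCC)CCCCCCCc1cc(OCc2ccccc2)cc(OS(=O)(=O)OCC(Cl)(Cl)Cl)c1)OC(C)=O | intermediate
29 | (S)-11-[3-(benzyloxy)-5-{[(2,2,2-trichloroethoxy)sulfonyl]oxy}phenyl]undecan-4-yl 2-[(S)-8-acetoxyundecyl]-4-hydroxy-6-methoxybenzoate | CCC[C@@H](CCCCCCCc1cc(O)cc(OC)c1C(=O)O[C@@H](CCC)CCCCCCCc1cc(OCc2ccccc2)cc(OS(=O)(=O)OCC(Cl)(Cl)Cl)c1)OC(C)=O | intermediate
30 | (S)-11-[3-hydroxy-5-{[(2,2,2-trichloroethoxy)sulfonyl]oxy}phenyl]undecan-4-yl 2-[(S)-8-acetoxyundecyl]-4,6-dihydroxybenzoate | CCC[C@@H](CCCCCCCc1cc(O)cc(O)c1C(=O)O[C@@H](CCC)CCCCCCCc1cc(O)cc(OS(=O)(=O)OCC(Cl)(Cl)Cl)c1)OC(C)=O | intermediate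
31 | Integracin D ammonium salt | CCC[C@@H](CCCCCCCc1cc(O)cc(O)c1C(=O)O[C@@H](CCC)CCCCCCCc1cc(O)cc(OS(=O)(=O)[O-])c1)OC(C)=O.[NH4+] | intermediate
32 | Integracin D, (S)-11-[3-hydroxy-5-(sulfooxy)phenyl]undecan-4-yl 2-[(S)-8-acetoxyundecyl]-4,6-dihydroxybenzoate | CCC[C@@H](CCCCCCCc1cc(O)cc(O)c1C(=O)O[C@@H](CCC)CCCCCCCc1cc(O)cc(OS(=O)(=O)O)c1)OC(C)=O | target

## Step count and risks

Total: 17 steps. Longest linear sequence: 10 steps (steps 1, 2, 7, 8, 9, 10, 11, 15, 16, 17).

**Step 15 (key step).** The β-alkyl ynoate is only a moderate dienophile, so the cycloaddition may be slower than thermal decay or oligomerisation of the ketene acetal diene. Conjugate addition without ring closure is a second possible diversion.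

Fallback, from 20 to 30: the ynoate 20 would be heated with 5,5-dimethyl-1,3-bis(trimethylsilyloxy)cyclohexa-1,3-diene F1, made from dimedone by double O-silylation. This diene tolerates higher temperatures and forms the same two ring bonds. The bicyclo[2.2.2]octadiene adduct F2 would aromatise by retro-Diels–Alder loss of 2-methylpropene to the bis(trimethylsilyl) ether F3. Crude F3 would be treated with BCl3 and pentamethylbenzene at −78 °C to remove the benzyl ether, and the silyl ethers would fall off on aqueous work-up. Since no methyl ether is formed, this joins the route at 30.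

**Step 16.** Cleavage of the chelated methyl ether may need temperatures at which the Lewis acid begins to attack the sulfate diester or the esters, so the result could be incomplete deprotection or loss of the sulfate mask.

Fallback, from 29 to 31: the two ether types would be removed by different mechanisms. MgI2·OEt2 in toluene would open only the methyl ether ortho to the ester carbonyl, by chelation and iodide attack, giving the benzyl ether and trichloroethyl sulfate of the free resorcylate F4. Transfer hydrogenolysis of F4 (Pd/C, HCO2NH4, MeOH) would then remove the benzyl group and the trichloroethyl group together and return to the route at the ammonium salt 31.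

**Step 6.** Sulfation or chlorination at the secondary hydroxyl may compete with reaction at the phenol, lowering the selectivity for the mono-sulfate.

Fallback, from 6 to 11: the carbinol would be protected before the coupling. Silylation of 6 (TBSCl, imidazole) would give (S)-tert-butyldimethyl(undec-10-en-4-yloxy)silane F5. Hydroboration with one equivalent of 9-BBN would give the alkylborane F6, and coupling with 8 as in step 5 would give the phenol F7. Sulfation as in step 6 would give the silylated sulfate F8, and HF·pyridine in THF would remove the silyl ether to rejoin the route at 11. This also removes the free hydroxyl from the hydroboration of step 5.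

**Step 8.** The triple bond has to move over six positions under strongly basic conditions; the migration may stall at internal isomers or be accompanied by base-induced degradation.

Fallback, from 3 to 15: the terminal alkyne would be brought in masked. (8-Bromooct-1-yn-1-yl)trimethylsilane F9, from 1,6-dibromohexane and lithium (trimethylsilyl)acetylide, would be converted into its Grignard reagent F10. Addition of F10 to epoxide 3 with CuI catalysis would give (S)-13-(trimethylsilyl)tridec-12-yn-4-ol F11, and K2CO3 in MeOH would remove the silyl group to rejoin the route at 15. This replaces steps 7 and 8.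

## Further compounds

F1 | step 15 | 5,5-dimethyl-1,3-bis(trimethylsilyloxy)cyclohexa-1,3-diene | CC1(C)CC(O[Si](C)(C)C)=CC(O[Si](C)(C)C)=C1
F2 | step 15 | bicyclo[2.2.2]octa-2,5-diene cycloadduct of 20 and F1 (bridgehead configuration undefined, lost on cycloreversion) | CCC[C@@H](CCCCCCCC1=C(C(=O)O[C@@H](CCC)CCCCCCCc3cc(OCc4ccccc4)cc(OS(=O)(=O)OCC(Cl)(Cl)Cl)c3)C2(O[Si](C)(C)C)CC(C)(C)C1C(O[Si](C)(C)C)=C2)OC(C)=O
F3 | step 15 | (S)-11-[3-(benzyloxy)-5-{[(2,2,2-trichloroethoxy)sulfonyl]oxy}phenyl]undecan-4-yl 2-[(S)-8-acetoxyundecyl]-4,6-bis(trimethylsilyloxy)benzoate | CCC[C@@H](CCCCCCCc1cc(O[Si](C)(C)C)cc(O[Si](C)(C)C)c1C(=O)O[C@@H](CCC)CCCCCCCc1cc(OCc2ccccc2)cc(OS(=O)(=O)OCC(Cl)(Cl)Cl)c1)OC(C)=O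
F4 | step 16 | (S)-11-[3-(benzyloxy)-5-{[(2,2,2-trichloroethoxy)sulfonyl]oxy}phenyl]undecan-4-yl 2-[(S)-8-acetoxyundecyl]-4,6-dihydroxybenzoate | CCC[C@@H](CCCCCCCc1cc(O)cc(O)c1C(=O)O[C@@H](CCC)CCCCCCCc1cc(OCc2ccccc2)cc(OS(=O)(=O)OCC(Cl)(Cl)Cl)c1)OC(C)=O
F5 | step 6 | (S)-tert-butyldimethyl(undec-10-en-4-yloxy)silane | CCC[C@H](O[Si](C)(C)C(C)(C)C)CCCCCC=C
F6 | step 6 | 9-[(S)-8-(tert-butyldimethylsilyloxy)undecyl]-9-borabicyclo[3.3.1]nonane | CCC[C@H](O[Si](C)(C)C(C)(C)C)CCCCCCCB1C2CCCC1CCC2
F7 | step 6 | (S)-3-(benzyloxy)-5-[8-(tert-butyldimethylsilyloxy)undecyl]phenol | CCC[C@H](O[Si](C)(C)C(C)(C)C)CCCCCCCc1cc(O)cc(OCc2ccccc2)c1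
F8 | step 6 | 3-(benzyloxy)-5-[(S)-8-(tert-butyldimethylsilyloxy)undecyl]phenyl 2,2,2-trichloroethyl sulfate | CCC[C@H](O[Si](C)(C)C(C)(C)C)CCCCCCCc1cc(OCc2ccccc2)cc(OS(=O)(=O)OCC(Cl)(Cl)Cl)c1
F9 | step 8 | (8-bromooct-1-yn-1-yl)trimethylsilane | C[Si](C)(C)C#CCCCCCCBr
F10 | step 8 | [8-(trimethylsilyl)oct-7-yn-1-yl]magnesium bromide | C[Si](C)(C)C#CCCCCCC[Mg]Br
F11 | step 8 | (S)-13-(trimethylsilyl)tridec-12-yn-4-ol | CCC[C@H](O)CCCCCCCC#C[Si](C)(C)C
A1 | alternative 1 | 1-fluoro-3,5-diisopropoxybenzene | CC(C)Oc1cc(F)cc(OC(C)C)c1
A2 | alternative 1 | 3,5-diisopropoxybenzyne | CC(C)OC1=CC(OC(C)C)=CC#C1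
A3 | alternative 1 | [(S)-8-(tert-butyldimethylsilyloxy)undecyl]magnesium bromide | CCC[C@@H](CCCCCCC[Mg]Br)O[Si](C)(C)C(C)(C)C
A4 | alternative 1 | 2-[(S)-8-(tert-butyldimethylsilyloxy)undecyl]-4,6-diisopropoxybenzoic acid | CCC[C@@H](CCCCCCCc1cc(OC(C)C)cc(OC(C)C)c1C(=O)O)O[Si](C)(C)C(C)(C)C
A5 | alternative 2 | 2-(tert-butyldimethylsilyl)-1,3-dithiane | CC(C)(C)[Si](C)(C)C1SCCCS1
A6 | alternative 2 | 1,3-bis(benzyloxy)-5-(5-iodopentyl)benzene | ICCCCCc1cc(OCc2ccccc2)cc(OCc2ccccc2)c1
A7 | alternative 2 | 2-{5-[3,5-bis(benzyloxy)phenyl]pentyl}-2-[(S)-2-(tert-butyldimethylsilyloxy)pentyl]-1,3-dithiane | CCC[C@@H](CC1(CCCCCc2cc(OCc3ccccc3)cc(OCc3ccccc3)c2)SCCCS1)O[Si](C)(C)C(C)(C)C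
A8 | alternative 3 | 3-[(S)-8-(tert-butyldimethylsilyloxy)undecyl]cyclobut-2-en-1-one | CCC[C@@H](CCCCCCCC1=CC(=O)C1)O[Si](C)(C)C(C)(C)C
A9 | alternative 3 | (triisopropylsilyloxy)ethyne | C#CO[Si](C(C)C)(C(C)C)C(C)C
A10 | alternative 3 | 3-[(S)-8-(tert-butyldimethylsilyloxy)undecyl]-5-(triisopropylsilyloxy)phenol | CCC[C@@H](CCCCCCCc1cc(O)cc(O[Si](C(C)C)(C(C)C)C(C)C)c1)O[Si](C)(C)C(C)(C)C
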